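**Plan**
- The target is an achiral pentaphenyl tetraether; rings are lettered A to E from the 2,4,6-trihydroxyphenyl end. The retrosynthesis first removes twelve O-alkyl groups, then cuts the aryl–oxygen bonds D–E, C–D and B–C, each on the side of the outer ring.
- Ring B, numbered from the carbon that bears the ring A oxygen (C1), has H at C2, OH at C3 and oxygens at C4 and C5. The C1 and C3 oxygens sit meta across an unsubstituted C2, the resorcinol monoether pattern that a vinylketene and an ynol ether give on benzannulation.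
- Ring B is therefore cut at C2–C3 and C1–C6, into an aryl ethynyl ether (C1, C2 and the A–O–B oxygen) and a 3,4-dioxygenated cyclobutenone (C3 to C6).
- Forward order: the ring A ynol ether, ring B by benzannulation, rings C and D by two SNAr/Baeyer–Villiger cycles, ring E by copper-catalysed etherification, then global dealkylation.
- The target has no stereocentre; the racemic sp3 centres of the cyclobutenone and of two transient intermediates vanish when ring B aromatises.

Key step: step 4

Assumption: the two fluorodimethoxybenzaldehydes used as donors of rings C and D are treated as catalogue building blocks.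

**Step 1**
Reactants: 1 2,4,6-trimethoxyphenol; 2 trichloroethylene
Product: 4 2-{[(E)-1,2-dichloroethenyl]oxy}-1,3,5-trimethoxybenzene, via dichloroacetylene 3 (not isolated)
Conditions: K2CO3, DMF, 70 °C
Reagents that add atoms: none
Why: Carbonate should dehydrochlorinate trichloroethylene to dichloroacetylene, to which the hindered phenoxide adds in anti fashion (nucleophilic addition to a haloalkyne), the known route to aryl (E)-1,2-dichlorovinyl ethers, so that the crowded A–O bond is made before ring B exists.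

**Step 2**
Reactants: 4 2-{[(E)-1,2-dichloroethenyl]oxy}-1,3,5-trimethoxybenzene
Product: 7 2-(ethynyloxy)-1,3,5-trimethoxybenzene, via chloroethynyl ether 5 (not isolated), via lithium acetylide 6 (not isolated)
Conditions: n-BuLi (2.2 equiv), THF, −78 °C; then H2O, −78 °C
Reagents that add atoms: none
Why: Elimination of HCl to the chloroalkyne followed by lithium–chlorine exchange and protonation is the established dichlorovinyl ether route to terminal ynol ethers; ring lithiation between the methoxy groups is too slow at −78 °C, and the product is kept cold in solution and used at once.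

**Step 3**
Reactants: 8 benzyloxyacetyl chloride; 9 ethoxyacetylene
Product: 11 rac-4-(benzyloxy)-3-ethoxycyclobut-2-en-1-one, via benzyloxyketene 10 (not isolated)
Conditions: Et3N, Et2O, 0 °C to rt, slow addition of 8 to excess 9
Reagents that add atoms: none
Why: Dehydrochlorination of the acid chloride gives the alkoxyketene, which should undergo the known ketene–alkoxyacetylene [2+2] cycloaddition with the carbonyl carbon bonding to the alkyne CH; the C4 centre is racemic and is destroyed in step 4.

**Step 4**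
Reactants: 11 rac-4-(benzyloxy)-3-ethoxycyclobut-2-en-1-one; 7 2-(ethynyloxy)-1,3,5-trimethoxybenzene
Product: 16 2-(benzyloxy)-3-ethoxy-5-(2,4,6-trimethoxyphenoxy)phenol, via vinylketene 12 (not isolated), via vinylcyclobutenone 13 (not isolated), via dienylketene 14 (not isolated), via cyclohexadienone 15 (not isolated)
Conditions: 11 (1.5 equiv), PhMe, 80 to 110 °C; then KOH, MeOH, rt
Reagents that add atoms: none
Why: Thermal 4π electrocyclic opening of 11, with the benzyloxy group turning outward, should give vinylketene 12, whose ketene carbon is attacked by the unsubstituted, nucleophilic carbon of ynol ether 7 in a [2+2] cycloaddition to vinylcyclobutenone 13, and a second 4π opening gives dienylketene 14. Ring B then closes by 6π electrocyclisation of 14, in which the ketene carbon (C3 of ring B) rejoins the benzyloxy-bearing carbon (C4), and the resulting dienone 15 tautomerises to phenol 16. The closest known reaction is the Danheiser benzannulation of cyclobutenones with alkoxyacetylenes to resorcinol monoethers. No stereocentre is formed that survives, since the racemic centres of 11, 13 and 15 are erased on aromatisation. The selectivity needed is the orientation of the ketene–alkyne [2+2] addition, which the polarisation of the ynol ether secures, so that the alkyne CH becomes C2 bonded to C3 and the aryloxy carbon becomes C1 bonded to C6. The closure needs the cis dienylketene, which reversible opening of 13 supplies, and the alkaline work-up cleaves any ester formed between the product phenol and excess ketene.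

**Step 5**
Reactants: 16 2-(benzyloxy)-3-ethoxy-5-(2,4,6-trimethoxyphenoxy)phenol
Product: 17 2-(benzyloxy)-1-ethoxy-3-methoxy-5-(2,4,6-trimethoxyphenoxy)benzene
Conditions: MeI, K2CO3, acetone, reflux
Reagents that add atoms: iodomethane, CI
Why: Williamson methylation of the only free phenol caps the C3 oxygen, so that the next step frees the C4 oxygen alone.

**Step 6**
Reactants: 17 2-(benzyloxy)-1-ethoxy-3-methoxy-5-(2,4,6-trimethoxyphenoxy)benzene
Product: 18 2-ethoxy-6-methoxy-4-(2,4,6-trimethoxyphenoxy)phenol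
Conditions: H2 (1 atm), 10% Pd/C, EtOAc–EtOH, rt
Reagents that add atoms: none
Why: Catalytic hydrogenolysis cleaves the benzyl ether selectively, since methyl, ethyl and diaryl ethers are inert under these conditions.

**Step 7**
Reactants: 18 2-ethoxy-6-methoxy-4-(2,4,6-trimethoxyphenoxy)phenol; 19 2-fluoro-4,6-dimethoxybenzaldehyde
Product: 20 2-[2-ethoxy-6-methoxy-4-(2,4,6-trimethoxyphenoxy)phenoxy]-4,6-dimethoxybenzaldehyde
Conditions: Cs2CO3, DMSO, 110 °C, argon
Reagents that add atoms: none
Why: Nucleophilic aromatic substitution by addition–elimination: the ortho formyl group stabilises the Meisenheimer intermediate, the methoxy groups sit on carbons that carry no charge in it, and displacement of fluoride from fluorobenzaldehydes by 2,6-dialkoxyphenoxides is well precedented.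

**Step 8**
Reactants: 20 2-[2-ethoxy-6-methoxy-4-(2,4,6-trimethoxyphenoxy)phenoxy]-4,6-dimethoxybenzaldehyde
Product: 22 2-[2-ethoxy-6-methoxy-4-(2,4,6-trimethoxyphenoxy)phenoxy]-4,6-dimethoxyphenol, via aryl formate 21 (not isolated)
Conditions: mCPBA (1.2 equiv), CH2Cl2, 0 °C to rt; then K2CO3 (cat.), MeOH, rt
Reagents that add atoms: mCPBA (3-chloroperoxybenzoic acid), OOC(=O)c1cccc(Cl)c1
Why: Baeyer–Villiger oxidation of the Dakin type: the electron-rich 2,4,6-trioxygenated aryl group migrates in preference to hydride, and methanolysis of the formate frees the ring C phenol at the position that must carry ring D.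

**Step 9**
Reactants: 22 2-[2-ethoxy-6-methoxy-4-(2,4,6-trimethoxyphenoxy)phenoxy]-4,6-dimethoxyphenol; 23 4-fluoro-2,6-dimethoxybenzaldehyde
Product: 24 4-{2-[2-ethoxy-6-methoxy-4-(2,4,6-trimethoxyphenoxy)phenoxy]-4,6-dimethoxyphenoxy}-2,6-dimethoxybenzaldehyde
Conditions: Cs2CO3, DMSO, 120 °C, argon
Reagents that add atoms: none
Why: Nucleophilic aromatic substitution as in step 7, here para to the formyl group, placing the aldehyde where ring D needs its oxygen for ring E.

**Step 10**
Reactants: 24 4-{2-[2-ethoxy-6-methoxy-4-(2,4,6-trimethoxyphenoxy)phenoxy]-4,6-dimethoxyphenoxy}-2,6-dimethoxybenzaldehyde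
Product: 26 4-{2-[2-ethoxy-6-methoxy-4-(2,4,6-trimethoxyphenoxy)phenoxy]-4,6-dimethoxyphenoxy}-2,6-dimethoxyphenol, via aryl formate 25 (not isolated)
Conditions: mCPBA (1.2 equiv), CH2Cl2, 0 °C to rt; then K2CO3 (cat.), MeOH, rt
Reagents that add atoms: mCPBA (3-chloroperoxybenzoic acid), OOC(=O)c1cccc(Cl)c1
Why: Baeyer–Villiger oxidation of a 2,6-dimethoxy-4-aryloxybenzaldehyde with aryl migration, followed by methanolysis of the formate, as in step 8.

**Step 11**
Reactants: 26 4-{2-[2-ethoxy-6-methoxy-4-(2,4,6-trimethoxyphenoxy)phenoxy]-4,6-dimethoxyphenoxy}-2,6-dimethoxyphenol; 27 5-iodo-1,2,3-trimethoxybenzene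
Product: 28 5-(4-{2-[2-ethoxy-6-methoxy-4-(2,4,6-trimethoxyphenoxy)phenoxy]-4,6-dimethoxyphenoxy}-2,6-dimethoxyphenoxy)-1,2,3-trimethoxybenzene
Conditions: CuI (10 mol%), picolinic acid (20 mol%), K3PO4, DMSO, 90 °C, argon
Reagents that add atoms: none
Why: Ullmann-type C–O coupling with the CuI/picolinic acid system, which is established for 2,6-disubstituted phenols and electron-rich aryl iodides; the iodide has no ortho substituent and brings ring E with its three oxygens in place, saving one oxidation step.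

**Step 12**
Reactants: 28 5-(4-{2-[2-ethoxy-6-methoxy-4-(2,4,6-trimethoxyphenoxy)phenoxy]-4,6-dimethoxyphenoxy}-2,6-dimethoxyphenoxy)-1,2,3-trimethoxybenzene
Product: 29 5-(4-{2-[2,6-dihydroxy-4-(2,4,6-trihydroxyphenoxy)phenoxy]-4,6-dihydroxyphenoxy}-2,6-dihydroxyphenoxy)benzene-1,2,3-triol (CNP0227069.0)
Conditions: BBr3 (30 equiv), CH2Cl2, −78 °C to rt; then H2O, 0 °C, argon, degassed solvents
Reagents that add atoms: none
Why: BBr3 cleavage of alkyl aryl ethers, in which bromide attacks the O-alkyl carbon of the boron-complexed ether, should remove the eleven methyl groups and the ethyl group while the diaryl ether bonds, which offer no carbon open to SN2 attack, stay intact; the aryloxyboron species, which are no single compound, are hydrolysed on work-up.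

**Compound list**
1 | 2,4,6-trimethoxyphenol | COc1cc(OC)c(O)c(OC)c1 | starting material
2 | trichloroethylene | ClC=C(Cl)Cl | starting material
3 | dichloroacetylene | ClC#CCl | intermediate
4 | 2-{[(E)-1,2-dichloroethenyl]oxy}-1,3,5-trimethoxybenzene | COc1cc(OC)c(O/C(Cl)=C\Cl)c(OC)c1 | intermediate
5 | 2-[(chloroethynyl)oxy]-1,3,5-trimethoxybenzene | COc1cc(OC)c(OC#CCl)c(OC)c1 | intermediate
6 | lithium (2,4,6-trimethoxyphenoxy)acetylide | [Li]C#COc1c(OC)cc(OC)cc1OC | intermediate
7 | 2-(ethynyloxy)-1,3,5-trimethoxybenzene | COc1cc(OC)c(OC#C)c(OC)c1 | intermediate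
8 | benzyloxyacetyl chloride | O=C(Cl)COCc1ccccc1 | starting material
9 | ethoxyacetylene | CCOC#C | starting material
10 | benzyloxyketene | O=C=COCc1ccccc1 | intermediate
11 | rac-4-(benzyloxy)-3-ethoxycyclobut-2-en-1-one (racemic, one enantiomer drawn) | CCOC1=CC(=O)[C@@H]1OCc1ccccc1 | intermediate
12 | (3Z)-4-(benzyloxy)-3-ethoxybuta-1,3-dien-1-one | O=C=C/C(OCC)=C/OCc1ccccc1 | intermediate
13 | rac-4-[(Z)-2-(benzyloxy)-1-ethoxyethenyl]-3-(2,4,6-trimethoxyphenoxy)cyclobut-2-en-1-one (racemic, one enantiomer drawn) | CCO/C(=C\OCc1ccccc1)[C@@H]1C(=O)C=C1Oc1c(OC)cc(OC)cc1OC | intermediate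
14 | (3E,5Z)-6-(benzyloxy)-5-ethoxy-3-(2,4,6-trimethoxyphenoxy)hexa-1,3,5-trien-1-one | O=C=C\C(Oc1c(OC)cc(OC)cc1OC)=C/C(OCC)=C/OCc1ccccc1 | intermediate
15 | rac-6-(benzyloxy)-5-ethoxy-3-(2,4,6-trimethoxyphenoxy)cyclohexa-2,4-dien-1-one (racemic, one enantiomer drawn) | CCOC1=CC(Oc2c(OC)cc(OC)cc2OC)=CC(=O)[C@@H]1OCc1ccccc1 | intermediate
16 | 2-(benzyloxy)-3-ethoxy-5-(2,4,6-trimethoxyphenoxy)phenol | CCOc1cc(Oc2c(OC)cc(OC)cc2OC)cc(O)c1OCc1ccccc1 | intermediate
17 | 2-(benzyloxy)-1-ethoxy-3-methoxy-5-(2,4,6-trimethoxyphenoxy)benzene | CCOc1cc(Oc2c(OC)cc(OC)cc2OC)cc(OC)c1OCc1ccccc1 | intermediate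
18 | 2-ethoxy-6-methoxy-4-(2,4,6-trimethoxyphenoxy)phenol | CCOc1cc(Oc2c(OC)cc(OC)cc2OC)cc(OC)c1O | intermediate
19 | 2-fluoro-4,6-dimethoxybenzaldehyde | COc1cc(F)c(C=O)c(OC)c1 | starting material
20 | 2-[2-ethoxy-6-methoxy-4-(2,4,6-trimethoxyphenoxy)phenoxy]-4,6-dimethoxybenzaldehyde | CCOc1cc(Oc2c(OC)cc(OC)cc2OC)cc(OC)c1Oc1cc(OC)cc(OC)c1C=O | intermediate
21 | 2-[2-ethoxy-6-methoxy-4-(2,4,6-trimethoxyphenoxy)phenoxy]-4,6-dimethoxyphenyl formate | CCOc1cc(Oc2c(OC)cc(OC)cc2OC)cc(OC)c1Oc1cc(OC)cc(OC)c1OC=O | intermediate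
22 | 2-[2-ethoxy-6-methoxy-4-(2,4,6-trimethoxyphenoxy)phenoxy]-4,6-dimethoxyphenol | CCOc1cc(Oc2c(OC)cc(OC)cc2OC)cc(OC)c1Oc1cc(OC)cc(OC)c1O | intermediate
23 | 4-fluoro-2,6-dimethoxybenzaldehyde | COc1cc(F)cc(OC)c1C=O | starting material
24 | 4-{2-[2-ethoxy-6-methoxy-4-(2,4,6-trimethoxyphenoxy)phenoxy]-4,6-dimethoxyphenoxy}-2,6-dimethoxybenzaldehyde | CCOc1cc(Oc2c(OC)cc(OC)cc2OC)cc(OC)c1Oc1cc(OC)cc(OC)c1Oc1cc(OC)c(C=O)c(OC)c1 | intermediate
25 | 4-{2-[2-ethoxy-6-methoxy-4-(2,4,6-trimethoxyphenoxy)phenoxy]-4,6-dimethoxyphenoxy}-2,6-dimethoxyphenyl formate | CCOc1cc(Oc2c(OC)cc(OC)cc2OC)cc(OC)c1Oc1cc(OC)cc(OC)c1Oc1cc(OC)c(OC=O)c(OC)c1 | intermediate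
26 | 4-{2-[2-ethoxy-6-methoxy-4-(2,4,6-trimethoxyphenoxy)phenoxy]-4,6-dimethoxyphenoxy}-2,6-dimethoxyphenol | CCOc1cc(Oc2c(OC)cc(OC)cc2OC)cc(OC)c1Oc1cc(OC)cc(OC)c1Oc1cc(OC)c(O)c(OC)c1 | intermediate
27 | 5-iodo-1,2,3-trimethoxybenzene | COc1cc(I)cc(OC)c1OC | starting material
28 | 5-(4-{2-[2-ethoxy-6-methoxy-4-(2,4,6-trimethoxyphenoxy)phenoxy]-4,6-dimethoxyphenoxy}-2,6-dimethoxyphenoxy)-1,2,3-trimethoxybenzene | CCOc1cc(Oc2c(OC)cc(OC)cc2OC)cc(OC)c1Oc1cc(OC)cc(OC)c1Oc1cc(OC)c(Oc2cc(OC)c(OC)c(OC)c2)c(OC)c1 | intermediate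
29 | 5-(4-{2-[2,6-dihydroxy-4-(2,4,6-trihydroxyphenoxy)phenoxy]-4,6-dihydroxyphenoxy}-2,6-dihydroxyphenoxy)benzene-1,2,3-triol (CNP0227069.0) | Oc1cc(O)c(Oc2cc(O)c(Oc3cc(O)cc(O)c3Oc3cc(O)c(Oc4cc(O)c(O)c(O)c4)c(O)c3)c(O)c2)c(O)c1 | target

**Step count**
Total: 12 steps. Longest linear sequence: 11 steps (1, 2, 4 to 12); step 3 is a one-step side branch.

**Steps most likely to fail**

Step 4. The terminal aryl ethynyl ether may polymerise, and the vinylketene may oligomerise, faster than the two combine at the temperature the cyclobutenone needs to open; acylation of the product phenol by ketene would lower the return further. The fallback gives up the benzannulation for ring B and builds phenol 18 from an intact arene, setting out from 23 and 1. Chelation-controlled mono-demethylation of 23 with BCl3 (CH2Cl2, −78 to 0 °C) should give 4-fluoro-2-hydroxy-6-methoxybenzaldehyde F1, and ethylation (EtI, K2CO3, DMF) then gives 2-ethoxy-4-fluoro-6-methoxybenzaldehyde F2. SNAr with phenol 1 (Cs2CO3, DMSO, 100 °C) gives 2-ethoxy-6-methoxy-4-(2,4,6-trimethoxyphenoxy)benzaldehyde F3. Baeyer–Villiger oxidation with mCPBA to 2-ethoxy-6-methoxy-4-(2,4,6-trimethoxyphenoxy)phenyl formate F4 and methanolysis come back to the route at 18.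

Step 12. Twelve ether cleavages must all go to completion, and the electron-rich dodecaphenol may be oxidised by air during aqueous work-up and chromatography, leaving partly alkylated or quinoid material that cannot be separated. The fallback, from 28, traps the crude product after the BBr3 cleavage and quench with Ac2O and pyridine as the stable 5-(4-{2-[2,6-diacetoxy-4-(2,4,6-triacetoxyphenoxy)phenoxy]-4,6-diacetoxyphenoxy}-2,6-diacetoxyphenoxy)benzene-1,2,3-triyl triacetate F5. This is purified on silica and then deacetylated with HCl in degassed MeOH under argon, which leaves only volatile by-products and comes back to the route at 29.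

Step 9. Addition of the doubly ortho-substituted phenoxide of 22 to fluoroaldehyde 23 may be sluggish, because the two ortho methoxy groups weaken the formyl group as an acceptor, and the phenoxide may decompose at the temperature then required. The fallback, from 22, replaces the addition–elimination by a copper-catalysed Ullmann etherification with commercial 4-bromo-2,6-dimethoxybenzaldehyde F6 (CuI, picolinic acid, K3PO4, DMSO, 90 °C), which forms the same C–O bond at the metal and comes back to the route at 24.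

**Further compounds**
F1 | step 4 | 4-fluoro-2-hydroxy-6-methoxybenzaldehyde | COc1cc(F)cc(O)c1C=O
F2 | step 4 | 2-ethoxy-4-fluoro-6-methoxybenzaldehyde | CCOc1cc(F)cc(OC)c1C=O
F3 | step 4 | 2-ethoxy-6-methoxy-4-(2,4,6-trimethoxyphenoxy)benzaldehyde | CCOc1cc(Oc2c(OC)cc(OC)cc2OC)cc(OC)c1C=O
F4 | step 4 | 2-ethoxy-6-methoxy-4-(2,4,6-trimethoxyphenoxy)phenyl formate | CCOc1cc(Oc2c(OC)cc(OC)cc2OC)cc(OC)c1OC=O
F5 | step 12 | 5-(4-{2-[2,6-diacetoxy-4-(2,4,6-triacetoxyphenoxy)phenoxy]-4,6-diacetoxyphenoxy}-2,6-diacetoxyphenoxy)benzene-1,2,3-triyl triacetate | CC(=O)Oc1cc(OC(C)=O)c(Oc2cc(OC(C)=O)c(Oc3cc(OC(C)=O)cc(OC(C)=O)c3Oc3cc(OC(C)=O)c(Oc4cc(OC(C)=O)c(OC(C)=O)c(OC(C)=O)c4)c(OC(C)=O)c3)c(OC(C)=O)c2)c(OC(C)=O)c1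
F6 | step 9 | 4-bromo-2,6-dimethoxybenzaldehyde (purchased) | COc1cc(Br)cc(OC)c1C=O
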